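The route cuts the 2,2-dimethyldihydropyranone ring (O1, C2, C3, C4, C4a, C8a) at C3–C4 and C4a–C8a. Its C4–C4a unit comes from Meldrum's acid as a masked ketene. A chiral glutaric half-ester acylates Meldrum's acid (C4a–C8a); the acylketene released on heating is trapped by isobutene in a hetero-[4+2] addition (C3–C4 and O1–C2). The precursor is thus an open-chain half-ester, and the ring oxygen is fixed next to C8 before the carbocycle exists. The phloroglucinol ring is then annulated, C6 is alkylated with a cyclobutane aldehyde made by Wolff ring contraction, and palladium-catalysed dearomative prenylation sets the quaternary centre before ester hydrolysis.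

Key step: step 2

Assumption: atom numbers follow the chromanone skeleton of the target (O1, C2 to C8a), the target is handled as the drawn tautomer of an enolised β-triketone, and for each chiral catalyst the antipode that gives the stated configuration is the one used.

Step 1
Reactants: 1 4-propyloxane-2,6-dione (3-propylglutaric anhydride)
Product: 2 (3S)-5-methoxy-5-oxo-3-propylpentanoic acid
Conditions: MeOH, (DHQD)2AQN (cat.), Et2O, −40 °C
Reagents that add atoms: methanol CO
Why: Cinchona-alkaloid-catalysed desymmetrising methanolysis of a meso anhydride, in which the catalyst activates methanol as a general base and differentiates the two enantiotopic carbonyl groups, which should set the side-chain stereocentre (S in 2, R in the target after the change of priorities).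

Step 2
Reactants: 2 (3S)-5-methoxy-5-oxo-3-propylpentanoic acid; 3 2,2-dimethyl-1,3-dioxane-4,6-dione (Meldrum's acid); 4 2-methylprop-1-ene (isobutene)
Product: 7 methyl (3S)-3-[(2,2-dimethyl-4-oxo-3,4-dihydro-2H-pyran-6-yl)methyl]hexanoate, via acyl Meldrum's acid 5 (not isolated), via acylketene 6 (not isolated)
Conditions: DCC, DMAP, CH2Cl2, 0 °C to rt; filter, aq. KHSO4 wash, concentrate; then 4 (20 equiv), PhMe, sealed tube, 100 °C
Reagents that add atoms: none
Why: Proposed new method: DCC/DMAP C-acylation of Meldrum's acid by the free acid of 2 forms the bond that becomes C4a–C8a and gives 5, which on heating loses acetone and CO2 to the acylketene 6; isobutene then adds across the O=C–C=C=O unit of 6 in a pseudopericyclic hetero-[4+2] cycloaddition, its nucleophilic CH2 terminus bonding to the ketene carbon (the C3–C4 bond) and its tertiary carbon to the acyl oxygen (O1–C2). The closest known reaction type is the thermolysis of acyl Meldrum's acids or dioxinones with [4+2] capture of the acylketene by enol ethers or by acetone, and the new element is an unactivated 1,1-disubstituted alkene as the two-atom partner, whose polarisation matches that of the known Lewis-acid acylation of isobutene. The dihydropyranone ring closes in the [4+2] mode, with the C–C and the C–O ring bond made in one asynchronous event. No stereocentre is formed, and the side-chain stereocentre of 2 is remote from every acidic position. The step needs periselectivity for [4+2] over [2+2] and capture of 6 before it dimerises, which the fixed s-cis acyl carbonyl, a large excess of isobutene and slow generation of 6 should secure. Regiochemistry is built in, because only one acyl group flanks the ketene, so O1 can only sit on the former carboxyl carbon C8a, next to the carbon that becomes C8.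

Step 3
Reactants: 7 methyl (3S)-3-[(2,2-dimethyl-4-oxo-3,4-dihydro-2H-pyran-6-yl)methyl]hexanoate
Product: 8 methyl (3S)-3-[(5-iodo-2,2-dimethyl-4-oxo-3,4-dihydro-2H-pyran-6-yl)methyl]hexanoate
Conditions: I2, pyridine, CH2Cl2, 0 °C to rt
Reagents that add atoms: iodine II
Why: α-Iodination of a cyclic vinylogous ester by iodine–pyridine (addition–elimination), which should occur only at C5 of the pyranone, the enol-ether β-carbon and the sole nucleophilic vinylic position.

Step 4
Reactants: 8 methyl (3S)-3-[(5-iodo-2,2-dimethyl-4-oxo-3,4-dihydro-2H-pyran-6-yl)methyl]hexanoate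
Product: 10 methyl (3S)-3-[(5-acetyl-2,2-dimethyl-4-oxo-3,4-dihydro-2H-pyran-6-yl)methyl]hexanoate, via enol ether 9 (not isolated)
Conditions: tributyl(1-ethoxyvinyl)stannane, Pd(PPh3)4 (cat.), CuI (cat.), PhMe, 90 °C; then 1 M HCl, THF, rt
Reagents that add atoms: tributyl(1-ethoxyvinyl)stannane CCCC[Sn](CCCC)(CCCC)C(=C)OCC; water O
Why: Stille cross-coupling of the α-iodoenone with an acetyl anion equivalent, then acid hydrolysis of the enol ether 9 to the methyl ketone, which should place the future C5 and C6 of the chromanone on C4a.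

Step 5
Reactants: 10 methyl (3S)-3-[(5-acetyl-2,2-dimethyl-4-oxo-3,4-dihydro-2H-pyran-6-yl)methyl]hexanoate
Product: 12 methyl (3R)-3-(5,7-dihydroxy-2,2-dimethyl-4-oxo-3,4-dihydro-2H-chromen-8-yl)hexanoate, via diester 11 (not isolated)
Conditions: NaH, (MeO)2CO, THF, 0 to 65 °C; then aq. HCl
Reagents that add atoms: dimethyl carbonate COC(=O)OC
Why: Double Claisen ([5+1]) annulation in which the vinylogous γ-carbanion (the CH2 on C6 of the pyranone) is carbomethoxylated to 11 and the acetyl enolate then closes the carbocycle by Dieckmann condensation, tautomerisation to the phloroglucinol-type arene driving the sequence, with no new stereocentre kept (the one in 11 is lost on aromatisation).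

Step 6
Reactants: 13 4,4-dimethylcyclopent-2-en-1-one; 14 4,4,5,5-tetramethyl-2-(prop-1-en-2-yl)-1,3,2-dioxaborolane
Product: 15 (4R)-3,3-dimethyl-4-(prop-1-en-2-yl)cyclopentan-1-one
Conditions: [Rh(cod)Cl]2 (cat.), (R)-BINAP, KOH (cat.), dioxane/H2O, 60 °C
Reagents that add atoms: none
Why: Rhodium-catalysed asymmetric conjugate addition of the alkenylboron reagent (Hayashi–Miyaura reaction), in which the (R)-BINAP–rhodium complex selects the enone face and should set the ring stereocentre as R.

Step 7
Reactants: 15 (4R)-3,3-dimethyl-4-(prop-1-en-2-yl)cyclopentan-1-one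
Product: 17 (3R)-2-diazo-4,4-dimethyl-3-(prop-1-en-2-yl)cyclopentan-1-one, via trifluoroacetyl ketone 16 (not isolated)
Conditions: LiN(SiMe3)2, THF, −78 °C, then CF3CO2CH2CF3; then MsN3, Et3N, H2O, MeCN, rt
Reagents that add atoms: 2,2,2-trifluoroethyl trifluoroacetate O=C(OCC(F)(F)F)C(F)(F)F (atoms stay in 16 only); methanesulfonyl azide CS(=O)(=O)N=[N+]=[N-]
Why: Detrifluoroacetylative diazo transfer, in which kinetic deprotonation should occur at the CH2 next to the methine and not at the CH2 flanked by the quaternary carbon, so that the diazo group is placed beside the isopropenyl-bearing carbon.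

Step 8
Reactants: 17 (3R)-2-diazo-4,4-dimethyl-3-(prop-1-en-2-yl)cyclopentan-1-one
Product: 19 methyl (1R,2R)-3,3-dimethyl-2-(prop-1-en-2-yl)cyclobutane-1-carboxylate, via ketene 18 (not isolated)
Conditions: hν (Hg lamp, Pyrex), MeOH, rt; then NaOMe (cat.), MeOH, 50 °C
Reagents that add atoms: methanol CO
Why: Photochemical Wolff rearrangement with ring contraction and capture of ketene 18 by methanol, then base equilibration of the ester α-carbon to the more stable trans-1,2-disubstituted cyclobutane, which should set the second ring stereocentre under thermodynamic control.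

Step 9
Reactants: 19 methyl (1R,2R)-3,3-dimethyl-2-(prop-1-en-2-yl)cyclobutane-1-carboxylate
Product: 20 (1R,2R)-3,3-dimethyl-2-(prop-1-en-2-yl)cyclobutane-1-carbaldehyde
Conditions: iBu2AlH, CH2Cl2, −78 °C; Rochelle salt work-up
Reagents that add atoms: none
Why: Partial hydride reduction of the ester, which should stop at the aldehyde because the tetrahedral aluminium hemiacetal persists at low temperature.

Step 10
Reactants: 12 methyl (3R)-3-(5,7-dihydroxy-2,2-dimethyl-4-oxo-3,4-dihydro-2H-chromen-8-yl)hexanoate; 20 (1R,2R)-3,3-dimethyl-2-(prop-1-en-2-yl)cyclobutane-1-carbaldehyde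
Product: 22 methyl (3R)-3-[6-{[(1S,2R)-3,3-dimethyl-2-(prop-1-en-2-yl)cyclobutyl]methyl}-5,7-dihydroxy-2,2-dimethyl-4-oxo-3,4-dihydro-2H-chromen-8-yl]hexanoate, via o-quinone methide 21 (not isolated)
Conditions: L-proline (cat.), Hantzsch ester, CH2Cl2/MeOH, rt
Reagents that add atoms: none
Why: Three-component reductive alkylation (Knoevenagel-type condensation to the o-quinone methide 21 and conjugate hydride transfer from the Hantzsch ester) at C6, the only free nucleophilic ring carbon, with no new stereocentre and with the aldehyde α-carbon returning to the trans form if it epimerises.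

Step 11
Reactants: 22 methyl (3R)-3-[6-{[(1S,2R)-3,3-dimethyl-2-(prop-1-en-2-yl)cyclobutyl]methyl}-5,7-dihydroxy-2,2-dimethyl-4-oxo-3,4-dihydro-2H-chromen-8-yl]hexanoate
Product: 23 methyl (3R)-3-[(6R)-6-{[(1S,2R)-3,3-dimethyl-2-(prop-1-en-2-yl)cyclobutyl]methyl}-5-hydroxy-2,2-dimethyl-6-(3-methylbut-2-en-1-yl)-4,7-dioxo-3,4,6,7-tetrahydro-2H-chromen-8-yl]hexanoate
Conditions: tert-butyl (3-methylbut-2-en-1-yl) carbonate, Pd2(dba)3·CHCl3 (cat.), DACH-phenyl Trost ligand (enantiomer chosen for the 6R product), THF, 0 °C to rt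
Reagents that add atoms: tert-butyl (3-methylbut-2-en-1-yl) carbonate CC(C)=CCOC(=O)OC(C)(C)C
Why: Tsuji–Trost allylic alkylation with dearomatisation, in which C6 (less hindered than C8, which carries the branched chain) attacks the unsubstituted terminus of the dimethylallylpalladium complex while O-allylation stays reversible, and the chiral ligand pocket selects the arene face and should set the quaternary stereocentre as 6R.

Step 12
Reactants: 23 methyl (3R)-3-[(6R)-6-{[(1S,2R)-3,3-dimethyl-2-(prop-1-en-2-yl)cyclobutyl]methyl}-5-hydroxy-2,2-dimethyl-6-(3-methylbut-2-en-1-yl)-4,7-dioxo-3,4,6,7-tetrahydro-2H-chromen-8-yl]hexanoate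
Product: 24 (3R)-3-[(6R)-6-{[(1S,2R)-3,3-dimethyl-2-(prop-1-en-2-yl)cyclobutyl]methyl}-5-hydroxy-2,2-dimethyl-6-(3-methylbut-2-en-1-yl)-4,7-dioxo-3,4,6,7-tetrahydro-2H-chromen-8-yl]hexanoic acid (the target)
Conditions: Me3SnOH, 1,2-dichloroethane, 70 °C; then 5% aq. HCl
Reagents that add atoms: trimethyltin hydroxide C[Sn](C)(C)O
Why: Mild methyl ester hydrolysis by trimethyltin hydroxide, chosen because it should leave the enolised β-triketone, the two alkenes and the closed pyranone ring untouched and does not affect any stereocentre.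

Compound list
1 | 4-propyloxane-2,6-dione (3-propylglutaric anhydride) | CCCC1CC(=O)OC(=O)C1 | starting material
2 | (3S)-5-methoxy-5-oxo-3-propylpentanoic acid | OC(=O)C[C@H](CCC)CC(=O)OC | intermediate
3 | 2,2-dimethyl-1,3-dioxane-4,6-dione (Meldrum's acid) | CC1(C)OC(=O)CC(=O)O1 | starting material
4 | 2-methylprop-1-ene (isobutene) | C=C(C)C | starting material
5 | methyl (3S)-3-[2-(2,2-dimethyl-4,6-dioxo-1,3-dioxan-5-ylidene)-2-hydroxyethyl]hexanoate (acyl Meldrum's acid, not isolated) | COC(=O)C[C@@H](CCC)CC(O)=C1C(=O)OC(C)(C)OC1=O | intermediate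
6 | methyl (3S)-5,7-dioxo-3-propylhept-6-enoate (acylketene, not isolated) | COC(=O)C[C@@H](CCC)CC(=O)C=C=O | intermediate
7 | methyl (3S)-3-[(2,2-dimethyl-4-oxo-3,4-dihydro-2H-pyran-6-yl)methyl]hexanoate | CC1(C)CC(=O)C=C(C[C@H](CCC)CC(=O)OC)O1 | intermediate
8 | methyl (3S)-3-[(5-iodo-2,2-dimethyl-4-oxo-3,4-dihydro-2H-pyran-6-yl)methyl]hexanoate | CC1(C)CC(=O)C(I)=C(C[C@H](CCC)CC(=O)OC)O1 | intermediate
9 | methyl (3S)-3-{[5-(1-ethoxyethenyl)-2,2-dimethyl-4-oxo-3,4-dihydro-2H-pyran-6-yl]methyl}hexanoate (enol ether, not isolated) | CC1(C)CC(=O)C(C(=C)OCC)=C(C[C@H](CCC)CC(=O)OC)O1 | intermediate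
10 | methyl (3S)-3-[(5-acetyl-2,2-dimethyl-4-oxo-3,4-dihydro-2H-pyran-6-yl)methyl]hexanoate | CC1(C)CC(=O)C(C(C)=O)=C(C[C@H](CCC)CC(=O)OC)O1 | intermediate
11 | dimethyl (3R)-2-(5-acetyl-2,2-dimethyl-4-oxo-3,4-dihydro-2H-pyran-6-yl)-3-propylpentanedioate (both C2 epimers, not isolated) | CC1(C)CC(=O)C(C(C)=O)=C(C(C(=O)OC)[C@H](CCC)CC(=O)OC)O1 | intermediate
12 | methyl (3R)-3-(5,7-dihydroxy-2,2-dimethyl-4-oxo-3,4-dihydro-2H-chromen-8-yl)hexanoate | CC1(C)CC(=O)c2c(O)cc(O)c([C@H](CCC)CC(=O)OC)c2O1 | intermediate
13 | 4,4-dimethylcyclopent-2-en-1-one | CC1(C)CC(=O)C=C1 | starting material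
14 | 4,4,5,5-tetramethyl-2-(prop-1-en-2-yl)-1,3,2-dioxaborolane | CC(=C)B1OC(C)(C)C(C)(C)O1 | starting material
15 | (4R)-3,3-dimethyl-4-(prop-1-en-2-yl)cyclopentan-1-one | C=C(C)[C@H]1CC(=O)CC1(C)C | intermediate
16 | (3R)-4,4-dimethyl-3-(prop-1-en-2-yl)-2-(trifluoroacetyl)cyclopentan-1-one (both C2 epimers and enol, not isolated) | C=C(C)[C@H]1C(C(=O)C(F)(F)F)C(=O)CC1(C)C | intermediate
17 | (3R)-2-diazo-4,4-dimethyl-3-(prop-1-en-2-yl)cyclopentan-1-one | C=C(C)[C@H]1C(=[N+]=[N-])C(=O)CC1(C)C | intermediate
18 | [(2R)-3,3-dimethyl-2-(prop-1-en-2-yl)cyclobutylidene]methanone (ketene, not isolated) | C=C(C)[C@H]1C(=C=O)CC1(C)C | intermediate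
19 | methyl (1R,2R)-3,3-dimethyl-2-(prop-1-en-2-yl)cyclobutane-1-carboxylate | C=C(C)[C@H]1[C@H](C(=O)OC)CC1(C)C | intermediate
20 | (1R,2R)-3,3-dimethyl-2-(prop-1-en-2-yl)cyclobutane-1-carbaldehyde | C=C(C)[C@H]1[C@H](C=O)CC1(C)C | intermediate
21 | methyl (3R)-3-[6-{[(1S,2R)-3,3-dimethyl-2-(prop-1-en-2-yl)cyclobutyl]methylidene}-5-hydroxy-2,2-dimethyl-4,7-dioxo-3,4,6,7-tetrahydro-2H-chromen-8-yl]hexanoate (o-quinone methide, not isolated) | C=C(C)[C@H]1[C@H](C=C2C(=O)C([C@H](CCC)CC(=O)OC)=C3OC(C)(C)CC(=O)C3=C2O)CC1(C)C | intermediate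
22 | methyl (3R)-3-[6-{[(1S,2R)-3,3-dimethyl-2-(prop-1-en-2-yl)cyclobutyl]methyl}-5,7-dihydroxy-2,2-dimethyl-4-oxo-3,4-dihydro-2H-chromen-8-yl]hexanoate | C=C(C)[C@H]1[C@H](Cc2c(O)c3C(=O)CC(C)(C)Oc3c([C@H](CCC)CC(=O)OC)c2O)CC1(C)C | intermediate
23 | methyl (3R)-3-[(6R)-6-{[(1S,2R)-3,3-dimethyl-2-(prop-1-en-2-yl)cyclobutyl]methyl}-5-hydroxy-2,2-dimethyl-6-(3-methylbut-2-en-1-yl)-4,7-dioxo-3,4,6,7-tetrahydro-2H-chromen-8-yl]hexanoate | C=C(C)[C@H]1[C@H](C[C@]2(CC=C(C)C)C(=O)C([C@H](CCC)CC(=O)OC)=C3OC(C)(C)CC(=O)C3=C2O)CC1(C)C | intermediate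
24 | (3R)-3-[(6R)-6-{[(1S,2R)-3,3-dimethyl-2-(prop-1-en-2-yl)cyclobutyl]methyl}-5-hydroxy-2,2-dimethyl-6-(3-methylbut-2-en-1-yl)-4,7-dioxo-3,4,6,7-tetrahydro-2H-chromen-8-yl]hexanoic acid | C=C(C)[C@H]1[C@H](C[C@]2(CC=C(C)C)C(=O)C([C@H](CCC)CC(=O)O)=C3OC(C)(C)CC(=O)C3=C2O)CC1(C)C | target

Total step count: 12. Longest linear sequence: 8 steps (steps 1 to 5 and 10 to 12, from anhydride 1); the cyclobutane branch (steps 6 to 9) joins at step 10.

Steps most likely to fail

Step 2, the step carrying the proposed new method. Capture of the acylketene by the unactivated alkene may be too slow. Ketene dimerisation, [2+2] addition, or decay of the acyl Meldrum's acid to a methyl ketone could then take over. The fallback builds the same ring by known chemistry in three operations and gives up the one-pot formation of both bonds. It sets out from 2. Oxalyl chloride with catalytic DMF gives the acid chloride methyl (3R)-5-chloro-5-oxo-3-propylpentanoate F1. F1 acylates the kinetic lithium enolate of mesityl oxide (LiN(iPr)2, THF, −78 °C, two equivalents of enolate) at its methyl carbon to give the diketone methyl (3S)-9-methyl-5,7-dioxo-3-propyldec-8-enoate F2. Acid (TsOH in benzene, or HCl in MeOH) then closes the ring by 6-endo oxa-Michael addition of the enol oxygen. The fallback comes back to the route at 7.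

Step 11. Facial selectivity at C6 may be poor, or allylation at C8 or at oxygen may not revert. The fallback sets out from 22 and comes back at 23. It replaces the π-allylpalladium pathway by an ion-pair SN2 alkylative dearomatisation: prenyl bromide, CsOH·H2O, a cinchonidinium phase-transfer catalyst, toluene, low temperature. The C6 epimers would be separated by chromatography if the selectivity is incomplete. This fallback makes no new compound (F0).

Step 5. Carbomethoxylation may occur at the wrong carbanion (C3 of the pyranone), the side-chain ester may enter Claisen reactions, or strong base may erode the side-chain stereocentre by retro-Michael cleavage. The fallback sets out from iodide 8 and bypasses steps 4 and 5. Carbonylative coupling with potassium methyl malonate (Pd(OAc)2, Xantphos, CO, MgCl2, Et3N, with decarboxylation) should give the β-keto ester methyl (3S)-3-{[5-(3-methoxy-3-oxopropanoyl)-2,2-dimethyl-4-oxo-3,4-dihydro-2H-pyran-6-yl]methyl}hexanoate F3. Its Dieckmann closure at the γ-carbon (KOtBu, THF, 0 °C) and tautomerisation come back to the route at 12.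

Further compounds
F1 | step 2 | methyl (3R)-5-chloro-5-oxo-3-propylpentanoate | COC(=O)C[C@@H](CCC)CC(Cl)=O
F2 | step 2 | methyl (3S)-9-methyl-5,7-dioxo-3-propyldec-8-enoate | COC(=O)C[C@@H](CCC)CC(=O)CC(=O)C=C(C)C
F0 | step 11 | none | none
F3 | step 5 | methyl (3S)-3-{[5-(3-methoxy-3-oxopropanoyl)-2,2-dimethyl-4-oxo-3,4-dihydro-2H-pyran-6-yl]methyl}hexanoate | CC1(C)CC(=O)C(C(=O)CC(=O)OC)=C(C[C@H](CCC)CC(=O)OC)O1
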